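The data are simulated from invented constants; scatter was added.

1. Time comes first: these flasks run on separate rungs, and the runs autumn, spring and dawn let you read each rung before you reckon oak to alder.

| setting | autumn | spring | dawn | oak | cedar | larch | elm | alder |
|---|---|---|---|---|---|---|---|---|
| substrate | 0.0048 M (fed, over 4.0 min) | 0.023 M (fed, over 4.0 min) | 0.080 M (fed, over 4.0 min) | 0.0060 M (fed, over 4.0 min) | 0.012 M (fed, over 4.0 min) | 0.025 M (fed, over 4.0 min) | 0.050 M (fed, over 4.0 min) | 0.10 M (fed, over 4.0 min) |
| free catalyst | 0.13 mM | 0.13 mM | 0.13 mM | 0.13 mM | 0.13 mM | 0.13 mM | 0.13 mM | 0.13 mM |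
| remark | run made earlier; the fed solution adds 0.25 times the starting volume | run made earlier; the fed solution adds 0.25 times the starting volume | run made earlier; the fed solution adds 0.25 times the starting volume | the fed solution adds 0.25 times the starting volume | the fed solution adds 0.25 times the starting volume | the fed solution adds 0.25 times the starting volume | the fed solution adds 0.25 times the starting volume | the fed solution adds 0.25 times the starting volume |
| time |  |  |  | 30 min | 30 min | 30 min | 30 min | 30 min |

| run | time / min | product / % | substrate / % |
|---|---|---|---|
| autumn | 2.50 | 0.3 | 61.3 |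
| autumn | 5.00 | 1.8 | 95.7 |
| autumn | 8.00 | 3.5 | 92.0 |
| autumn | 15.0 | 7.1 | 84.2 |
| autumn | 30.0 | 14.5 | 69.5 |
| spring | 2.50 | 0.5 | 61.8 |
| spring | 5.00 | 1.4 | 96.5 |
| spring | 8.00 | 3.0 | 92.8 |
| spring | 15.0 | 6.5 | 84.6 |
| spring | 30.0 | 13.7 | 70.4 |
| dawn | 2.50 | 0.2 | 61.3 |
| dawn | 5.00 | 0.6 | 96.0 |
| dawn | 8.00 | 2.7 | 94.3 |
| dawn | 15.0 | 5.1 | 86.3 |
| dawn | 30.0 | 10.4 | 73.7 |

(each reading ± 0.3 percentage points)

- charges are per starting volume, the dose included; the dosed solution carries all of it
- "hardly changes" means that all values lie within two and a half points (for a concentration: within two and a half percent of the largest)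
- percentages count the whole charge, also what has not yet gone in

- amount of product at the end, in percent of the substrate charged for oak, cedar, larch, elm, alder, in this order
- how the row runs (falls, then rises / rises, then falls / falls all the way / hardly changes / rises all the way)

2. First rung: the binding of substrate to free catalyst. In autumn, product gains 0.00567 /min of the charge between 5.00 min and 8.00 min, and 0.00493 /min between 15.0 min and 30.0 min. In autumn no lag shows after the feed, so treat the bound share of catalyst as settled on the scale of these readings, a quasi-steady state.

3. Next rung: the feed. At 2.50 min, autumn shows 61.3% as substrate with 62.5% fed, so substrate follows the dose.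

4. Last rung: two drains on substrate. In autumn, from 8.00 min on, product forms at 0.00619 /min per unit of substrate; read as pseudo-first-order in substrate, that is a half-life of 112 min for this route taken by itself. The unaccounted part grows at 0.00647 /min per unit of substrate, about as fast. Product plus substrate at 30.0 min is 84.0% in autumn and 84.1% in dawn, so these two runs, at charges of 0.0048 M and 0.080 M, lose the same share within the scatter. The feed is far shorter than these half-lives, so count the charge as present from the start.

5. The charge. Let the free share of catalyst be f = c_half / (c_half + c(substrate)), with c(substrate) on the charge scale, and let product at the end go with f. Autumn over dawn gives a product ratio of 1.39, hence, as a reading that carries their scatter, 0.186 M: this is c_half, the half-point charge, where f is one half. Extrapolated to no charge, product at 30.0 min is 14.9%. The unused spring run comes out at 13.2% against 13.7% read, a gap of 0.50 percentage points beside a scatter of 0.3 points. Your own row runs from 14.4% at oak down to 9.67% at alder, falling.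

6. The forecast gives 14.4%, 14.1%, 13.4%, 12.1%, 9.6%; its row falls all the way. It reads the fall as “the catalysed route beginning to saturate”.

7. The flasks give 14.3%, 13.8%, 12.8%, 11.3%, 9.09%, so the row falls all the way, with alder 0.51 points under the forecast.

substrate + free catalyst ⇌ catalyst intermediate A (K = 9.60 /M, k = 5.10 /M/s); catalyst intermediate A ⇌ catalyst intermediate B (K = 1.50, k = 0.170 /s); catalyst intermediate B → free catalyst + product (k = 0.390 /s); substrate ⇌ dormant form (K = 2.40, k = 1.20 × 10⁻⁴ /s) At 4.00 min, alder holds 55.5% of its catalyst free; at 30.0 min, it holds 62.1% free, 28.4% as catalyst intermediate A and 9.58% as catalyst intermediate B. The half-point charge 0.186 M gives alder, on the charge scale, a free share of 65.0%. For elm it gives 78.8%, and elm stands at 71.5% free at 4.00 min and 77.1% free at 30.0 min.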